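**Plan**
- Retrosynthesis: in each 2',4'-dihydroxyphenyl ketone the C1'–C2' and C5'–C6' bonds are cut first, taking both resorcinol rings back to terminal ynones and a 1-methoxy-1,3-bis(silyloxy)butadiene. Next come the two C(=O)–C≡C bonds (N-methoxy-N-methylamides plus ethynyl Grignard), the two Cα–Cβ bonds of the arms (olefination of aldehydes) and last the diaryl ether C–O bond (SNAr).
- Enabling feature: in each resorcinol ring the acyl-bearing C1' lies between hydroxylated C2' and unsubstituted C6', and the second hydroxyl is on C4', para to C1'. C1' and C6' map onto a terminal ynone, C2'–C5' onto a 1,1,3-trioxygenated butadiene whose ketal carbon becomes C2'.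
- Forward order: rings A and B are bought and joined as the diaryl ether, both three-carbon arms are grown in parallel to a bis-ynone, and the two resorcinol rings are built last, together, by double cycloaddition–aromatisation. One desilylation ends the route.
- Stereochemistry: the target has no stereocentre and no stereogenic double bond. The E alkenes from the olefination are hydrogenated and the ketal centres of the cycloadduct disappear on aromatisation.

Key step: step 8

Remark: the double-bond geometry of the silyl enol ether and of the diene made from methyl acetoacetate has no bearing on the cycloaddition; one isomer is written for each.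

**Step 1**
Reactants: 1 4-fluoro-3-methoxybenzaldehyde; 2 4-(benzyloxy)-3-hydroxybenzaldehyde
Product: 3 4-[2-(benzyloxy)-5-formylphenoxy]-3-methoxybenzaldehyde
Conditions: K2CO3, DMF, 120 °C, N2
Reagents that add atoms: none
Why: Nucleophilic aromatic substitution (SNAr) should succeed because the fluoride of 1 is para to the formyl group and is displaced by the phenoxide of 2 through a stabilised Meisenheimer intermediate, while the benzyl ether keeps the 4-oxygen of ring B out of the reaction.

**Step 2**
Reactants: 3 4-[2-(benzyloxy)-5-formylphenoxy]-3-methoxybenzaldehyde; 4 diethyl {2-[methoxy(methyl)amino]-2-oxoethyl}phosphonate (2.4 equiv)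
Product: 5 (2E)-3-{4-(benzyloxy)-3-[2-methoxy-4-[(1E)-3-[methoxy(methyl)amino]-3-oxoprop-1-en-1-yl]phenoxy]phenyl}-N-methoxy-N-methylprop-2-enamide
Conditions: NaH, THF, 0 °C to rt
Reagents that add atoms: none
Why: A twofold Horner–Wadsworth–Emmons olefination of the two non-enolisable aryl aldehydes with the stabilised phosphonate anion should give both (E)-enamides and brings in the arms directly at the amide oxidation level.

**Step 3**
Reactants: 5 bis[(E)-N-methoxy-N-methylacrylamide] of the benzyl-protected diaryl ether
Product: 6 3-{4-hydroxy-3-[2-methoxy-4-[3-[methoxy(methyl)amino]-3-oxopropyl]phenoxy]phenyl}-N-methoxy-N-methylpropanamide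
Conditions: H2 (1 atm), Pd/C (10 wt%), EtOAc–MeOH, rt
Reagents that add atoms: none
Why: Catalytic hydrogenation over palladium on carbon should saturate both cinnamamide C=C bonds and hydrogenolyse the benzyl ether in the same operation, while the N–O bonds of the amides and the diaryl ether resist one atmosphere of hydrogen at room temperature.

**Step 4**
Reactants: 6 phenol bis(N-methoxy-N-methylpropanamide)
Product: 7 3-{4-[(tert-butyldimethylsilyl)oxy]-3-[2-methoxy-4-[3-[methoxy(methyl)amino]-3-oxopropyl]phenoxy]phenyl}-N-methoxy-N-methylpropanamide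
Conditions: TBSCl, imidazole, DMF, rt
Reagents that add atoms: tert-butyldimethylsilyl chloride (TBSCl), CC(C)(C)[Si](C)(C)Cl
Why: Standard silylation of a phenol with a silyl chloride and imidazole should mask the only acidic hydroxyl, so that it neither consumes Grignard reagent in the next step nor protonates the acid-sensitive diene later.

**Step 5**
Reactants: 7 silyl-protected bis(N-methoxy-N-methylpropanamide); 8 ethynylmagnesium bromide (excess)
Product: 10 5-{4-[(tert-butyldimethylsilyl)oxy]-3-[2-methoxy-4-(3-oxopent-4-yn-1-yl)phenoxy]phenyl}pent-1-yn-3-one, via bis(bromomagnesium) hemiaminal adduct 9 (not isolated)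
Conditions: HC≡CMgBr, THF, 0 °C; inverse quench into ice-cold aq. NaHSO4
Reagents that add atoms: none
Why: In this Weinreb ketone synthesis each N-methoxy-N-methylamide should take up one alkynyl Grignard to give the chelated tetrahedral adduct 9, which resists over-addition and releases the terminal ynone only during the cold acidic quench that also traps the liberated amine as its salt.

**Step 6**
Reactants: 11 methyl acetoacetate
Product: 12 methyl (2E)-3-(trimethylsilyloxy)but-2-enoate
Conditions: Me3SiCl, Et3N, hexane, rt
Reagents that add atoms: chlorotrimethylsilane (Me3SiCl), C[Si](C)(C)Cl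
Why: O-Silylation of the enol form of a β-keto ester by the chlorosilane and amine pair is a standard silyl enol ether formation.

**Step 7**
Reactants: 12 methyl (2E)-3-(trimethylsilyloxy)but-2-enoate
Product: 14 (1Z)-1-methoxy-1,3-bis(trimethylsilyloxy)buta-1,3-diene, via lithium dienolate 13 (not isolated)
Conditions: LiN(iPr)2, THF, −78 °C; Me3SiCl, −78 °C to rt; filtered under N2 and used at once
Reagents that add atoms: chlorotrimethylsilane (Me3SiCl), C[Si](C)(C)Cl
Why: γ-Deprotonation of the vinylogous ester by the lithium amide gives dienolate 13, and its O-silylation is the standard preparation of 1-alkoxy-1,3-bis(silyloxy)butadienes.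

**Step 8**
Reactants: 10 bis-ynone of the diaryl ether core; 14 (1Z)-1-methoxy-1,3-bis(trimethylsilyloxy)buta-1,3-diene (3 equiv, two molecules react)
Product: 16 verbenachalcone ring B tert-butyldimethylsilyl ether, via bis-cyclohexadiene cycloadduct 15 (not isolated)
Conditions: toluene, −20 °C to rt; then 1 M HCl, THF, 0 °C to rt
Reagents that add atoms: none
Why: Each molecule of the electron-rich diene 14 should add across one terminal ynone of 10 in an asynchronous normal-electron-demand Diels–Alder reaction (at the stepwise limit a Mukaiyama–Michael addition followed by Claisen-type closure of the allenolate onto the oxocarbenium carbon), the diene methylene C4 bonding to the ynone β-carbon (C6') and the ketene acetal carbon C1 to the α-carbon (C1'), which gives bis-cyclohexa-1,4-diene 15. On the acidic work-up the mixed methyl silyl ketal at C2' of each ring should collapse with loss of methanol, the silyl enol ether at C4' is hydrolysed and enolisation aromatises the ring, so that no oxidant is needed and all four arm phenols emerge free. The closest known reaction type is the cycloaddition–aromatisation of 1,1-dioxygenated 3-silyloxybutadienes with acetylenic ketones and esters, which gives resorcinol derivatives. Each of the two resorcinol rings closes as a six-membered carbocycle by intermolecular [4+2] annulation, carbons C2' to C5' coming from the diene and C1' and C6' from the ynone, with the C1'–C2' and C5'–C6' bonds made in this step. No stereocentre is created that persists, because the ketal carbons of 15 form without control and become planar arene carbons. The step needs regioselectivity, which the polarisation of the partners secures (largest diene HOMO coefficient at the methylene terminus, largest ynone LUMO coefficient at the unsubstituted β-carbon), and chemoselectivity, which rests on the uncatalysed diene attacking the activated C≡C and not the C=O group and on the short dilute-acid work-up cleaving trimethylsilyl groups while sparing the aryl tert-butyldimethylsilyl ether.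

**Step 9**
Reactants: 16 verbenachalcone ring B tert-butyldimethylsilyl ether
Product: 17 verbenachalcone
Conditions: Bu4NF, AcOH, THF, 0 °C
Reagents that add atoms: none
Why: Fluoride-induced cleavage of an aryl silyl ether, driven by Si–F bond formation and buffered with acetic acid so that the polyphenolic ketone never sits as a free phenoxide, should release the ring B phenol and give the target.

**Compound list**
1 | 4-fluoro-3-methoxybenzaldehyde | COc1cc(C=O)ccc1F | starting material
2 | 4-(benzyloxy)-3-hydroxybenzaldehyde | O=Cc1ccc(OCc2ccccc2)c(O)c1 | starting material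
3 | 4-[2-(benzyloxy)-5-formylphenoxy]-3-methoxybenzaldehyde | COc1cc(C=O)ccc1Oc1cc(C=O)ccc1OCc1ccccc1 | intermediate
4 | diethyl {2-[methoxy(methyl)amino]-2-oxoethyl}phosphonate | CCOP(=O)(OCC)CC(=O)N(C)OC | starting material
5 | (2E)-3-{4-(benzyloxy)-3-[2-methoxy-4-[(1E)-3-[methoxy(methyl)amino]-3-oxoprop-1-en-1-yl]phenoxy]phenyl}-N-methoxy-N-methylprop-2-enamide | COc1cc(/C=C/C(=O)N(C)OC)ccc1Oc1cc(/C=C/C(=O)N(C)OC)ccc1OCc1ccccc1 | intermediate
6 | 3-{4-hydroxy-3-[2-methoxy-4-[3-[methoxy(methyl)amino]-3-oxopropyl]phenoxy]phenyl}-N-methoxy-N-methylpropanamide | COc1cc(CCC(=O)N(C)OC)ccc1Oc1cc(CCC(=O)N(C)OC)ccc1O | intermediate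
7 | 3-{4-[(tert-butyldimethylsilyl)oxy]-3-[2-methoxy-4-[3-[methoxy(methyl)amino]-3-oxopropyl]phenoxy]phenyl}-N-methoxy-N-methylpropanamide | COc1cc(CCC(=O)N(C)OC)ccc1Oc1cc(CCC(=O)N(C)OC)ccc1O[Si](C)(C)C(C)(C)C | intermediate
8 | ethynylmagnesium bromide | C#C[Mg]Br | starting material
9 | bis(bromomagnesium alkoxide) of the bis-hemiaminal formed by addition of one ethynyl group to each amide carbonyl of 7 (formed in the flask; both hemiaminal carbons unspecified, lost on collapse) | COc1cc(CCC(O[Mg]Br)(C#C)N(C)OC)ccc1Oc1cc(CCC(O[Mg]Br)(C#C)N(C)OC)ccc1O[Si](C)(C)C(C)(C)C | intermediate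
10 | 5-{4-[(tert-butyldimethylsilyl)oxy]-3-[2-methoxy-4-(3-oxopent-4-yn-1-yl)phenoxy]phenyl}pent-1-yn-3-one (bis-ynone) | COc1cc(CCC(=O)C#C)ccc1Oc1cc(CCC(=O)C#C)ccc1O[Si](C)(C)C(C)(C)C | intermediate
11 | methyl acetoacetate | COC(=O)CC(C)=O | starting material
12 | methyl (2E)-3-(trimethylsilyloxy)but-2-enoate | COC(=O)/C=C(\C)O[Si](C)(C)C | intermediate
13 | lithium 1-methoxy-3-(trimethylsilyloxy)buta-1,3-dien-1-olate (formed in the flask) | [Li+].CO/C([O-])=C/C(=C)O[Si](C)(C)C | intermediate
14 | (1Z)-1-methoxy-1,3-bis(trimethylsilyloxy)buta-1,3-diene | CO/C(O[Si](C)(C)C)=C/C(=C)O[Si](C)(C)C | intermediate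
15 | bis-cycloadduct in which each arm ketone carries a 6-methoxy-4,6-bis(trimethylsilyloxy)cyclohexa-1,4-dien-1-yl ring (formed in the flask; both ketal carbons unspecified, lost on aromatisation) | COc1cc(CCC(=O)C2=CCC(O[Si](C)(C)C)=CC2(OC)O[Si](C)(C)C)ccc1Oc1cc(CCC(=O)C2=CCC(O[Si](C)(C)C)=CC2(OC)O[Si](C)(C)C)ccc1O[Si](C)(C)C(C)(C)C | intermediate
16 | 3-{4-[(tert-butyldimethylsilyl)oxy]-3-[4-[3-(2,4-dihydroxyphenyl)-3-oxopropyl]-2-methoxyphenoxy]phenyl}-1-(2,4-dihydroxyphenyl)propan-1-one (verbenachalcone ring B silyl ether) | COc1cc(CCC(=O)c2ccc(O)cc2O)ccc1Oc1cc(CCC(=O)c2ccc(O)cc2O)ccc1O[Si](C)(C)C(C)(C)C | intermediate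
17 | verbenachalcone, 1-(2,4-dihydroxyphenyl)-3-{3-[4-[3-(2,4-dihydroxyphenyl)-3-oxopropyl]-2-methoxyphenoxy]-4-hydroxyphenyl}propan-1-one | COc1cc(CCC(=O)c2ccc(O)cc2O)ccc1Oc1cc(CCC(=O)c2ccc(O)cc2O)ccc1O | target

**Step count**
Total steps: 9. Longest linear sequence: 7 (steps 1–5, 8 and 9); steps 6 and 7 make the diene in a side branch.

**Steps most likely to fail**

Step 8. The terminal ynones may oligomerise or be attacked at the carbonyl before ring closure, and adventitious acid may protodesilylate the diene, so that one arm stays unannulated. Partial loss of silanol instead of methanol at the ketal carbon would leave a 2'-methyl ether. The fallback gives up the cycloaddition, sets out from 3 and comes back to the route at 17. A Knoevenagel–Doebner condensation of 3 with malonic acid (pyridine, catalytic piperidine, 95 °C) would give (2E)-3-{4-(benzyloxy)-3-[4-[(E)-2-carboxyethenyl]-2-methoxyphenoxy]phenyl}prop-2-enoic acid F1. Hydrogenation over Pd/C would saturate both alkenes and remove the benzyl group to give 3-{3-[4-(2-carboxyethyl)-2-methoxyphenoxy]-4-hydroxyphenyl}propanoic acid F2. A twofold Friedel–Crafts acylation of excess resorcinol by F2 in BF3·OEt2 at 85 °C would then attach both 2,4-dihydroxyphenyl ketones and deliver 17 directly.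

Step 5. The N,O-dimethylhydroxylamine released on quench may add in conjugate fashion to the freshly formed terminal ynones, and the ynones may decompose under the basic magnesium salts. The fallback changes the oxidation level, sets out from 7 and comes back at 10. Reduction of both amides with iBu2AlH (THF, −78 °C) would give 3-{4-[(tert-butyldimethylsilyl)oxy]-3-[2-methoxy-4-(3-oxopropyl)phenoxy]phenyl}propanal F3. Addition of HC≡CMgBr would give 5-{4-[(tert-butyldimethylsilyl)oxy]-3-[4-(3-hydroxypent-4-yn-1-yl)-2-methoxyphenoxy]phenyl}pent-1-yn-3-ol F4 as a mixture of diastereomers. Oxidation of both propargylic alcohols with Dess–Martin periodinane (NaHCO3, CH2Cl2) would give 10 with no amine present.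

Step 1. Fluoride displacement next to the electron-donating, crowding ortho methoxy group may be slow, and at the temperature then needed the aldehydes may degrade by disproportionation or aerial oxidation. The fallback replaces SNAr by a copper-catalysed Ullmann diaryl ether coupling, sets out from 2 and comes back at 3. Phenol 2 and commercial 4-bromo-3-methoxybenzaldehyde would be coupled with CuCl, 2,2,6,6-tetramethylheptane-3,5-dione and Cs2CO3 in NMP at 120 °C. This fallback makes no new compound (F0).

**Further compounds**
F1 | step 8 | (2E)-3-{4-(benzyloxy)-3-[4-[(E)-2-carboxyethenyl]-2-methoxyphenoxy]phenyl}prop-2-enoic acid | COc1cc(/C=C/C(=O)O)ccc1Oc1cc(/C=C/C(=O)O)ccc1OCc1ccccc1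
F2 | step 8 | 3-{3-[4-(2-carboxyethyl)-2-methoxyphenoxy]-4-hydroxyphenyl}propanoic acid | COc1cc(CCC(=O)O)ccc1Oc1cc(CCC(=O)O)ccc1O
F3 | step 5 | 3-{4-[(tert-butyldimethylsilyl)oxy]-3-[2-methoxy-4-(3-oxopropyl)phenoxy]phenyl}propanal | COc1cc(CCC=O)ccc1Oc1cc(CCC=O)ccc1O[Si](C)(C)C(C)(C)C
F4 | step 5 | 5-{4-[(tert-butyldimethylsilyl)oxy]-3-[4-(3-hydroxypent-4-yn-1-yl)-2-methoxyphenoxy]phenyl}pent-1-yn-3-ol (mixture of diastereomers) | COc1cc(CCC(O)C#C)ccc1Oc1cc(CCC(O)C#C)ccc1O[Si](C)(C)C(C)(C)C
F0 | step 1 | none | none
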